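**Retrosynthetic overview**

- The target is the (3R,4R)-trans lactone (numbering O1, C2=O, C3, C4, C5). It is reached by O-debenzylation, after a temporary methyl ester on C3 has been removed (Krapcho) with equilibration to trans.
- Two bonds are made in one pot: the aryl(ipso)–CH2 bond of the 3,4-dimethoxybenzyl group on C4 (aryl copper attacking a cyclopropane CH2) and the C3–CH2 bond to the protected syringyl group (enolate plus benzylic bromide).
- Enabling feature: the benzylic CH2 on C4 lies γ to the lactone carbonyl (CH2–C4–C3–C2=O). CH2, C4 and C3 can therefore be closed to a cyclopropane fused to the lactone (a 3-oxabicyclo[3.1.0]hexan-2-one with an ester on the C3 bridgehead), in which the CH2 is a strained homo-Michael acceptor and C3 a latent enolate.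
- Ring order: cyclopropane and lactone are formed together from dimethyl malonate and (R)-epichlorohydrin, which supplies C4 (R). The cyclopropane is a temporary ring, opened in the key step. Both benzene rings are bought.

Key step: step 5

Remark on the chemistry: where C3 carries a hydrogen between two carbonyl groups (compounds F1 and F2 of the fallbacks) it is configurationally labile, and the trans epimer is drawn.

**Route**

Step 1
Reactants: 1 dimethyl malonate; 2 (R)-epichlorohydrin
Product: 3 methyl (1S,5R)-2-oxo-3-oxabicyclo[3.1.0]hexane-1-carboxylate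
Conditions: NaOMe (1 equiv), MeOH, 0 °C to reflux; 1 in slight excess
Reagents that add atoms: none
Why: Tandem malonate alkylation/cyclopropanation/lactonisation: the malonate anion opens the epoxide at its CH2 terminus, the alkoxide closes a new epoxide by displacing chloride (Payne-type), the malonate carbanion opens that epoxide 3-exo-tet with inversion, and the released alkoxide lactonises onto the cis ester, so the R centre of 2 becomes C5 (R) of 3 and C1 follows from the obligatory cis ring fusion.

Step 2
Reactants: 4 syringaldehyde (4-hydroxy-3,5-dimethoxybenzaldehyde)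
Product: 5 4-(benzyloxy)-3,5-dimethoxybenzaldehyde
Conditions: BnBr, K2CO3, DMF, 60 °C
Reagents that add atoms: benzyl bromide, BrCc1ccccc1
Why: Williamson ether synthesis on the phenoxide; the aldehyde is inert to carbonate.

Step 3
Reactants: 5 4-(benzyloxy)-3,5-dimethoxybenzaldehyde
Product: 6 [4-(benzyloxy)-3,5-dimethoxyphenyl]methanol
Conditions: NaBH4, MeOH, 0 °C
Reagents that add atoms: none
Why: Borohydride reduction of an aryl aldehyde to the benzylic alcohol; the ethers are untouched.

Step 4
Reactants: 6 [4-(benzyloxy)-3,5-dimethoxyphenyl]methanol
Product: 7 2-(benzyloxy)-5-(bromomethyl)-1,3-dimethoxybenzene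
Conditions: PBr3, CH2Cl2, 0 °C; used without storage
Reagents that add atoms: phosphorus tribromide, BrP(Br)Br
Why: The primary benzylic alcohol is converted to the bromide through its phosphite ester by SN2 attack of bromide; short contact at 0 °C should spare the benzyl and methyl ethers.

Step 5
Reactants: 8 4-bromo-1,2-dimethoxybenzene; 3 methyl (1S,5R)-2-oxo-3-oxabicyclo[3.1.0]hexane-1-carboxylate; 7 2-(benzyloxy)-5-(bromomethyl)-1,3-dimethoxybenzene
Product: 11 methyl (3R,4R)-3-[4-(benzyloxy)-3,5-dimethoxybenzyl]-4-(3,4-dimethoxybenzyl)-2-oxotetrahydrofuran-3-carboxylate, via arylmagnesium bromide 9 (not isolated), via magnesium enolate 10 (not isolated)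
Conditions: 8, Mg, THF, 40 °C; added to 3, CuBr·SMe2 (10 mol%), THF, −40 to −20 °C; then 7 (excess), DMPU, Bu4NI (cat.), −20 to 40 °C
Reagents that add atoms: none
Why: Magnesium insertion into 8 gives 9, which with catalytic Cu(I) forms an aryl cuprate that attacks the cyclopropane CH2 (C6) of 3 in an SN2-type homoconjugate (1,5-) addition, cleaving the C1–C6 bond to the lactone/ester-stabilised enolate 10, and reductive elimination from copper forms the aryl–CH2 bond. The closest known reaction type is the copper-catalysed ring opening of cyclopropane-1,1-dicarboxylates and of alkyl 2-oxo-3-oxabicyclo[3.1.0]hexane-1-carboxylates by Grignard reagents, followed here in the same flask by ordinary C-alkylation of a malonate-type enolate with a benzylic bromide. No ring is closed: the cyclopropane is opened with release of its strain and the lactone is kept. C4 is not touched (none of its bonds is made or broken), so its R configuration comes unchanged from 3; the new quaternary C3 is set by approach of 7 to the enolate face anti to the C4 arylmethyl group, and either outcome would converge because the ester is removed in step 6. The step needs attack at C6 rather than at the ring-fusion carbon C5 or at a carbonyl: C6 is the only cyclopropane carbon with an open backside (that of C5 lies inside the bicycle), and the soft organocopper at low temperature prefers the strained C–C σ* to the ester and lactone C=O. C- over O-alkylation is favoured by the soft benzylic bromide, and the excess of 7 also consumes residual arylmetal before warming.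

Step 6
Reactants: 11 methyl (3R,4R)-3-[4-(benzyloxy)-3,5-dimethoxybenzyl]-4-(3,4-dimethoxybenzyl)-2-oxotetrahydrofuran-3-carboxylate
Product: 13 (3R,4R)-3-[4-(benzyloxy)-3,5-dimethoxybenzyl]-4-(3,4-dimethoxybenzyl)dihydrofuran-2(3H)-one, via cis lactone 12 (not isolated)
Conditions: LiCl, H2O, DMSO, 150 °C; then DBU, 60 °C, same pot
Reagents that add atoms: none
Why: Krapcho dealkoxycarbonylation: chloride demethylates the ester by SN2, the carboxylate loses CO2 to the lactone enolate and water protonates it; protonation can give the cis lactone 12 beside 13, and DBU equilibrates C3 through the enolate to the more stable trans arrangement, while C4 has no acidic hydrogen and stays R.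

Step 7
Reactants: 13 (3R,4R)-3-[4-(benzyloxy)-3,5-dimethoxybenzyl]-4-(3,4-dimethoxybenzyl)dihydrofuran-2(3H)-one
Product: 14 (3R,4R)-4-(3,4-dimethoxybenzyl)-3-(4-hydroxy-3,5-dimethoxybenzyl)dihydrofuran-2(3H)-one
Conditions: H2 (1 atm), Pd/C, EtOAc/EtOH, rt
Reagents that add atoms: none
Why: Hydrogenolysis of the aryl benzyl ether on palladium; the lactone, the aryl methyl ethers and both stereocentres are inert under these neutral conditions.

**Compound list**

1 | dimethyl malonate | COC(=O)CC(=O)OC | starting material
2 | (R)-epichlorohydrin | ClC[C@H]1CO1 | starting material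
3 | methyl (1S,5R)-2-oxo-3-oxabicyclo[3.1.0]hexane-1-carboxylate | O=C1OC[C@@H]2C[C@]12C(=O)OC | intermediate
4 | syringaldehyde (4-hydroxy-3,5-dimethoxybenzaldehyde) | COc1cc(C=O)cc(OC)c1O | starting material
5 | 4-(benzyloxy)-3,5-dimethoxybenzaldehyde | COc1cc(C=O)cc(OC)c1OCc1ccccc1 | intermediate
6 | [4-(benzyloxy)-3,5-dimethoxyphenyl]methanol | COc1cc(CO)cc(OC)c1OCc1ccccc1 | intermediate
7 | 2-(benzyloxy)-5-(bromomethyl)-1,3-dimethoxybenzene | COc1cc(CBr)cc(OC)c1OCc1ccccc1 | intermediate
8 | 4-bromo-1,2-dimethoxybenzene | COc1ccc(Br)cc1OC | starting material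
9 | (3,4-dimethoxyphenyl)magnesium bromide | COc1ccc([Mg]Br)cc1OC | intermediate
10 | bromomagnesium enolate of methyl (4R)-4-(3,4-dimethoxybenzyl)-2-oxotetrahydrofuran-3-carboxylate | COc1ccc(C[C@H]2COC(O[Mg]Br)=C2C(=O)OC)cc1OC | intermediate
11 | methyl (3R,4R)-3-[4-(benzyloxy)-3,5-dimethoxybenzyl]-4-(3,4-dimethoxybenzyl)-2-oxotetrahydrofuran-3-carboxylate | COc1ccc(C[C@H]2COC(=O)[C@]2(C(=O)OC)Cc2cc(OC)c(OCc3ccccc3)c(OC)c2)cc1OC | intermediate
12 | (3S,4R)-3-[4-(benzyloxy)-3,5-dimethoxybenzyl]-4-(3,4-dimethoxybenzyl)dihydrofuran-2(3H)-one (cis) | COc1ccc(C[C@H]2COC(=O)[C@H]2Cc2cc(OC)c(OCc3ccccc3)c(OC)c2)cc1OC | intermediate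
13 | (3R,4R)-3-[4-(benzyloxy)-3,5-dimethoxybenzyl]-4-(3,4-dimethoxybenzyl)dihydrofuran-2(3H)-one (trans) | COc1ccc(C[C@H]2COC(=O)[C@@H]2Cc2cc(OC)c(OCc3ccccc3)c(OC)c2)cc1OC | intermediate
14 | (3R,4R)-4-(3,4-dimethoxybenzyl)-3-(4-hydroxy-3,5-dimethoxybenzyl)dihydrofuran-2(3H)-one | COc1ccc(C[C@H]2COC(=O)[C@@H]2Cc2cc(OC)c(O)c(OC)c2)cc1OC | target

**Totals**

Total step count: 7.
Longest linear sequence: 6 steps (steps 2, 3, 4, 5, 6, 7, from syringaldehyde).

**Steps most likely to fail**

Step 5. The aryl nucleophile may add to the lactone or ester carbonyl of 3 in competition with opening of the cyclopropane, and the chelated magnesium enolate may alkylate so slowly that the benzylic bromide is lost to side reactions. The fallback reverses the polarity of the aryl–CH2 bond formation; it sets out from 3 and returns at 11. Iodide opens 3 at the cyclopropane CH2 (NaI, TMSCl, MeCN, 0 °C to rt, aqueous work-up) to give methyl (3S,4R)-4-(iodomethyl)-2-oxotetrahydrofuran-3-carboxylate F1. Nickel-catalysed reductive cross-electrophile coupling of this primary iodide with 8 (NiI2, 4,4′-di-tert-butyl-2,2′-bipyridine, Zn, DMA, 60 °C), run without base so that the iodide cannot close back to the cyclopropane, should form the same aryl–CH2 bond and give methyl (3S,4R)-4-(3,4-dimethoxybenzyl)-2-oxotetrahydrofuran-3-carboxylate F2. C-alkylation of that β-dicarbonyl compound with 7 (K2CO3, acetone, reflux) gives 11.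

Step 6. Protonation of the enolate formed on decarboxylation from the face remote from the C4 substituent leads to the cis lactone, the base equilibration may stay incomplete, and long heating may open the lactone. The fallback sets C3 by C–C bond formation instead of protonation; it sets out from the enolate 10 of step 5 and returns at 13. The enolate is quenched with aqueous NH4Cl instead of 7, which gives methyl (3S,4R)-4-(3,4-dimethoxybenzyl)-2-oxotetrahydrofuran-3-carboxylate F2, the compound already met in the fallback to step 5. The ester is removed at this stage, where C3 becomes a CH2 group and no stereochemical question arises (LiCl, H2O, DMSO, 140 °C), to give (4R)-4-(3,4-dimethoxybenzyl)dihydrofuran-2(3H)-one F3. Its lithium enolate (LiHMDS, THF, −78 °C) is alkylated with 7 (DMPU); attack anti to the C4 substituent under kinetic control should give 13 directly.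

Step 1. Direct displacement of chloride by the malonate anion, in competition with opening of the epoxide, leads to the enantiomeric cyclopropane and erodes the enantiomeric purity of 3, which no later step can restore. The fallback uses an electrophile for which direct displacement is by far the faster path; it sets out from 1 and returns at 3. Commercial (R)-glycidol is converted with Tf2O and 2,6-lutidine (CH2Cl2, −78 °C) to (2S)-oxiran-2-ylmethyl trifluoromethanesulfonate F4 (the descriptor changes, the centre is not touched). The sodium salt of 1 (NaH, THF, 0 °C) displaces the triflate with the epoxide intact to give dimethyl 2-{[(2R)-oxiran-2-yl]methyl}propanedioate F5. A second charge of base (NaOMe, MeOH, rt to 50 °C) brings about the 3-exo-tet opening of the epoxide with inversion and the lactonisation, which should give the same (1S,5R) lactone 3.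

**Further compounds**

F1 | step 5 | methyl (3S,4R)-4-(iodomethyl)-2-oxotetrahydrofuran-3-carboxylate | IC[C@H]1COC(=O)[C@@H]1C(=O)OC
F2 | step 5 | methyl (3S,4R)-4-(3,4-dimethoxybenzyl)-2-oxotetrahydrofuran-3-carboxylate | COc1ccc(C[C@H]2COC(=O)[C@@H]2C(=O)OC)cc1OC
F3 | step 6 | (4R)-4-(3,4-dimethoxybenzyl)dihydrofuran-2(3H)-one | COc1ccc(C[C@H]2COC(=O)C2)cc1OC
F4 | step 1 | (2S)-oxiran-2-ylmethyl trifluoromethanesulfonate | O=S(=O)(OC[C@@H]1CO1)C(F)(F)F
F5 | step 1 | dimethyl 2-{[(2R)-oxiran-2-yl]methyl}propanedioate | COC(=O)C(C[C@@H]1CO1)C(=O)OC
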